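**Retrosynthetic overview**
1. The enal is traced back to aryl aldehyde 10 (Wittig two-carbon extension, last step) and the free phenol to the MOM ether 9.
2. The 1,4-dioxane ring is the only ring built (both benzene rings are bought). It is cut at both C–O bonds into 3,4-dihydroxybenzaldehyde 6 and the trans-epoxy chloride 5. In the forward sense the benzylic C-3–O-4 bond forms first, and the ring closes by the O-1–C-2 bond (O-1 is the aryl oxygen para to the formyl carbon, C-2 the CH2OH-bearing carbon).
3. Enabling feature: the segment O-4–C-3H(aryl)–C-2H(CH2OH)–O-1 of the dioxane ring is a 1,2,3-trioxygenated three-carbon chain, a latent 3-aryl-epichlorohydrin. Benzylic C-3 takes the first phenoxide, and the exocyclic CH2OH oxygen serves as the relay epoxide oxygen that activates C-2. O-4 and O-1 sit meta and para to the carbonyl-bearing benzo carbon, so the catechol dianion has two oxygens of different nucleophilicity.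
4. Epoxy chloride 5 comes from sinapic acid 1 by MOM protection, iBu2AlH reduction, Sharpless asymmetric epoxidation (a temporary oxirane ring that sets both stereocentres) and Appel chlorination.

Key step: step 5

**Route**

Step 1
Reactants: 1 sinapic acid, (E)-3-(4-hydroxy-3,5-dimethoxyphenyl)prop-2-enoic acid
Product: 2 methoxymethyl (E)-3-[3,5-dimethoxy-4-(methoxymethoxy)phenyl]prop-2-enoate
Conditions: MOMCl (2.4 equiv), iPr2NEt (3 equiv), CH2Cl2, 0 °C to rt
Reagents that add atoms: chloromethyl methyl ether (MOMCl), COCCl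
Why: Williamson-type O-alkylation caps the phenol and the carboxylic acid in one operation; the aryl MOM ether should survive the hydride, peroxide, phosphine and strong-base steps that follow, and the MOM ester is consumed in step 2.

Step 2
Reactants: 2 methoxymethyl (E)-3-[3,5-dimethoxy-4-(methoxymethoxy)phenyl]prop-2-enoate
Product: 3 (E)-3-[3,5-dimethoxy-4-(methoxymethoxy)phenyl]prop-2-en-1-ol
Conditions: iBu2AlH (3.5 equiv), CH2Cl2, −78 to 0 °C; aq. potassium sodium tartrate work-up
Reagents that add atoms: none
Why: iBu2AlH reduction of the α,β-unsaturated ester proceeds by 1,2-hydride delivery and should leave the (E)-alkene and the aryl acetal untouched.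

Step 3
Reactants: 3 (E)-3-[3,5-dimethoxy-4-(methoxymethoxy)phenyl]prop-2-en-1-ol
Product: 4 [(2R,3R)-3-[3,5-dimethoxy-4-(methoxymethoxy)phenyl]oxiran-2-yl]methanol
Conditions: Ti(OiPr)4 (10 mol%), D-(−)-diisopropyl tartrate (12 mol%), tBuOOH (2 equiv, in decane), 4 Å molecular sieves, CH2Cl2, −20 °C
Reagents that add atoms: tert-butyl hydroperoxide, CC(C)(C)OO
Why: Sharpless asymmetric epoxidation, in which the titanium tartrate complex with D-(−)-tartrate should deliver oxygen to the alkene face that gives the (2R,3R) epoxide, the (E) geometry being transferred stereospecifically to the trans relationship of the two new stereocentres.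

Step 4
Reactants: 4 [(2R,3R)-3-[3,5-dimethoxy-4-(methoxymethoxy)phenyl]oxiran-2-yl]methanol
Product: 5 (2S,3R)-2-(chloromethyl)-3-[3,5-dimethoxy-4-(methoxymethoxy)phenyl]oxirane
Conditions: PPh3 (1.3 equiv), CCl4 (5 equiv), NaHCO3 (0.3 equiv), CH2Cl2, 40 °C
Reagents that add atoms: carbon tetrachloride, ClC(Cl)(Cl)Cl
Why: Appel reaction, in which chloride displaces the primary alkoxyphosphonium group at the CH2 carbon, so neither oxirane stereocentre is touched (the descriptor at C-2 changes from R to S only because CH2Cl now outranks the ring carbon).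

Step 5
Reactants: 5 (2S,3R)-2-(chloromethyl)-3-[3,5-dimethoxy-4-(methoxymethoxy)phenyl]oxirane; 6 3,4-dihydroxybenzaldehyde
Product: 9 (2S,3S)-3-[3,5-dimethoxy-4-(methoxymethoxy)phenyl]-2-(hydroxymethyl)-2,3-dihydro-1,4-benzodioxine-6-carbaldehyde, via chlorohydrin aryl ether 7 (not isolated), via terminal epoxide 8 (not isolated)
Conditions: 6, NaH (2.0 equiv), DMSO, 20 °C; then 5 (1.0 equiv), 20 to 55 °C; then H2O
Reagents that add atoms: none
Why: The disodium salt of 6 should attack the benzylic oxirane carbon of 5 through its more basic oxygen (the one meta to the formyl group, whose charge is not delocalised into the aldehyde) in an SN2 opening with inversion; the secondary alkoxide of 7 then expels chloride and transposes the epoxide to the terminal position with retention at that carbon (8), and the remaining phenoxide, para to the formyl group, opens this new epoxide at its substituted carbon with inversion, forming the O-1–C-2 bond and unveiling the CH2OH group. The closest known reaction type is the base-mediated annulation of catechols with enantiopure epichlorohydrin or glycidyl sulfonates to 2-hydroxymethyl-1,4-benzodioxanes, combined with the known benzylic opening of trans-3-arylglycidol derivatives by phenoxides. The one ring formed, the 1,4-dioxane ring, closes in the 6-exo-tet mode, which is stereoelectronically preferred over 7-endo attack at the CH2 terminus as in the parent epichlorohydrin case. Both stereocentres derive from the (2R,3R) epoxide of step 3 by stereospecific substitution: the aryl-bearing carbon is inverted once, and the CH2OH-bearing carbon is retained once and inverted once, which maps the trans-epoxide onto the trans-(2S,3S) benzodioxane. The step needs three selectivities: oxygen selectivity, secured by full double deprotonation so that the first alkylation occurs at the non-conjugated phenoxide; carbon selectivity in the first attack, secured by benzylic activation of the oxirane carbon and the modest leaving-group ability of a primary chloride; and exo selectivity in the closure, secured by the tether length.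

Step 6
Reactants: 9 (2S,3S)-3-[3,5-dimethoxy-4-(methoxymethoxy)phenyl]-2-(hydroxymethyl)-2,3-dihydro-1,4-benzodioxine-6-carbaldehyde
Product: 10 (2S,3S)-3-(4-hydroxy-3,5-dimethoxyphenyl)-2-(hydroxymethyl)-2,3-dihydro-1,4-benzodioxine-6-carbaldehyde
Conditions: 2 M aq. HCl, THF, 40 °C
Reagents that add atoms: none
Why: Specific-acid hydrolysis of the phenolic methoxymethyl acetal via its oxocarbenium ion; the ring ethers, the aldehyde and both stereocentres should be unaffected under these mild conditions (the trans arrangement is also the thermodynamically preferred one).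

Step 7
Reactants: 10 (2S,3S)-3-(4-hydroxy-3,5-dimethoxyphenyl)-2-(hydroxymethyl)-2,3-dihydro-1,4-benzodioxine-6-carbaldehyde
Product: 11 (E)-3-[(2S,3S)-3-(4-hydroxy-3,5-dimethoxyphenyl)-2-(hydroxymethyl)-2,3-dihydro-1,4-benzodioxin-6-yl]prop-2-enal
Conditions: Ph3P=CHCHO (1.2 equiv), toluene/THF, 80 °C
Reagents that add atoms: (triphenylphosphoranylidene)acetaldehyde, O=CC=P(c1ccccc1)(c1ccccc1)c1ccccc1
Why: Wittig reaction with the formyl-stabilised ylide should give the (E)-enal selectively through reversible oxaphosphetane formation; the ylide is too weakly basic to deprotonate the phenol or disturb the stereocentres.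

**Compound list**
1 | sinapic acid, (E)-3-(4-hydroxy-3,5-dimethoxyphenyl)prop-2-enoic acid | COc1cc(/C=C/C(=O)O)cc(OC)c1O | starting material
2 | methoxymethyl (E)-3-[3,5-dimethoxy-4-(methoxymethoxy)phenyl]prop-2-enoate | COCOC(=O)/C=C/c1cc(OC)c(OCOC)c(OC)c1 | intermediate
3 | (E)-3-[3,5-dimethoxy-4-(methoxymethoxy)phenyl]prop-2-en-1-ol | OC/C=C/c1cc(OC)c(OCOC)c(OC)c1 | intermediate
4 | [(2R,3R)-3-[3,5-dimethoxy-4-(methoxymethoxy)phenyl]oxiran-2-yl]methanol | OC[C@H]1O[C@@H]1c1cc(OC)c(OCOC)c(OC)c1 | intermediate
5 | (2S,3R)-2-(chloromethyl)-3-[3,5-dimethoxy-4-(methoxymethoxy)phenyl]oxirane | ClC[C@H]1O[C@@H]1c1cc(OC)c(OCOC)c(OC)c1 | intermediate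
6 | 3,4-dihydroxybenzaldehyde | O=Cc1ccc(O)c(O)c1 | starting material
7 | 3-{[(1S,2S)-3-chloro-1-[3,5-dimethoxy-4-(methoxymethoxy)phenyl]-2-hydroxypropyl]oxy}-4-hydroxybenzaldehyde (present as its disodium salt, not isolated) | ClC[C@H]([C@@H](Oc1cc(C=O)ccc1O)c1cc(OC)c(OCOC)c(OC)c1)O | intermediate
8 | 4-hydroxy-3-{(S)-[3,5-dimethoxy-4-(methoxymethoxy)phenyl][(2R)-oxiran-2-yl]methoxy}benzaldehyde (present as its sodium phenoxide, not isolated) | C1[C@H]([C@@H](Oc2cc(C=O)ccc2O)c2cc(OC)c(OCOC)c(OC)c2)O1 | intermediate
9 | (2S,3S)-3-[3,5-dimethoxy-4-(methoxymethoxy)phenyl]-2-(hydroxymethyl)-2,3-dihydro-1,4-benzodioxine-6-carbaldehyde | COCOc1c(OC)cc([C@@H]2Oc3cc(C=O)ccc3O[C@H]2CO)cc1OC | intermediate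
10 | (2S,3S)-3-(4-hydroxy-3,5-dimethoxyphenyl)-2-(hydroxymethyl)-2,3-dihydro-1,4-benzodioxine-6-carbaldehyde | COc1cc([C@@H]2Oc3cc(C=O)ccc3O[C@H]2CO)cc(OC)c1O | intermediate
11 | (E)-3-[(2S,3S)-3-(4-hydroxy-3,5-dimethoxyphenyl)-2-(hydroxymethyl)-2,3-dihydro-1,4-benzodioxin-6-yl]prop-2-enal | COc1cc([C@@H]2Oc3cc(/C=C/C=O)ccc3O[C@H]2CO)cc(OC)c1O | target

**Summary**
Total step count: 7.
Longest linear sequence: 7 steps (1 → 2 → 3 → 4 → 5 → 9 → 10 → 11); 6 is used as purchased.

**Steps most likely to fail**

Step 5. The first C–O bond may form through the wrong atoms: the conjugated para-phenoxide may attack first, or chloride may be displaced at CH2 instead of the oxirane opening at the benzylic carbon. The closure may also take the 7-endo course, and partial ionisation at the benzylic carbon would erode the trans relationship. The fallback fixes the oxygen by a protecting group and closes the ring by alcohol activation; it sets out from 4 and 6 and returns at 10. Compound 6 is allylated at its more acidic 4-hydroxyl (allyl bromide, NaHCO3, NaI cat., DMF, 40 °C) to 4-(allyloxy)-3-hydroxybenzaldehyde F1. Its single free phenol opens epoxy alcohol 4 at the benzylic carbon with inversion (NaOH, H2O/1,4-dioxane, 70 °C; no leaving group is present at CH2) to give 4-(allyloxy)-3-{[(1S,2R)-1-[3,5-dimethoxy-4-(methoxymethoxy)phenyl]-2,3-dihydroxypropyl]oxy}benzaldehyde F2. Silylation of the primary hydroxyl (TBSCl, imidazole, DMF, 0 °C) gives 4-(allyloxy)-3-{[(1S,2R)-3-[(tert-butyldimethylsilyl)oxy]-1-[3,5-dimethoxy-4-(methoxymethoxy)phenyl]-2-hydroxypropyl]oxy}benzaldehyde F3. Removal of the allyl group (Pd(PPh3)4 cat., K2CO3, MeOH, rt) gives 3-{[(1S,2R)-3-[(tert-butyldimethylsilyl)oxy]-1-[3,5-dimethoxy-4-(methoxymethoxy)phenyl]-2-hydroxypropyl]oxy}-4-hydroxybenzaldehyde F4. An intramolecular Mitsunobu etherification (PPh3, DIAD, THF, 0 °C to rt) then closes the same O-1–C-2 bond with inversion at the only available carbon to give (2S,3S)-2-{[(tert-butyldimethylsilyl)oxy]methyl}-3-[3,5-dimethoxy-4-(methoxymethoxy)phenyl]-2,3-dihydro-1,4-benzodioxine-6-carbaldehyde F5. Under the conditions of step 6 (2 M aq. HCl, THF, 40 °C), F5 should lose the silyl and the methoxymethyl group together and give 10. Because this sequence starts from 4, it is also independent of step 4.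

Step 3. The electron-rich benzylic epoxide may be opened at the benzylic carbon by isopropoxide, tartrate or hydroperoxide under Lewis-acid activation by the titanium alkoxide, with loss of material and of enantiomeric purity. The fallback replaces the Lewis-acidic metal catalyst by a chiral dioxirane in basic buffer; it sets out from 3 and returns at 4. Shi epoxidation of 3 (D-fructose-derived Shi ketone 30 mol%, KHSO5, K2CO3 buffer at about pH 10.5, MeCN/dimethoxymethane/H2O, 0 °C) is expected to deliver the same (2R,3R) epoxy alcohol 4; no new compound is made (F0).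

Step 7. The enal product may compete with aldehyde 10 for the ylide (over-homologation), and conversion of the electron-rich aldehyde may stall. The fallback builds the chain at the ester oxidation level, where a second olefination is impossible, and then adjusts the oxidation state; it sets out from 10 and returns at 11. Wittig reaction with ethyl (triphenylphosphoranylidene)acetate (toluene, 80 °C) gives ethyl (E)-3-[(2S,3S)-3-(4-hydroxy-3,5-dimethoxyphenyl)-2-(hydroxymethyl)-2,3-dihydro-1,4-benzodioxin-6-yl]prop-2-enoate F6. iBu2AlH (excess, CH2Cl2/THF, −78 °C) reduces it to 4-[(2S,3S)-2-(hydroxymethyl)-6-[(E)-3-hydroxyprop-1-en-1-yl]-2,3-dihydro-1,4-benzodioxin-3-yl]-2,6-dimethoxyphenol F7. Activated MnO2 (EtOAc, rt, short contact time) should then oxidise only the allylic alcohol to give 11.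

**Further compounds**
F1 | step 5 | 4-(allyloxy)-3-hydroxybenzaldehyde | O=Cc1ccc(OCC=C)c(O)c1
F2 | step 5 | 4-(allyloxy)-3-{[(1S,2R)-1-[3,5-dimethoxy-4-(methoxymethoxy)phenyl]-2,3-dihydroxypropyl]oxy}benzaldehyde | OC[C@H]([C@@H](Oc1cc(C=O)ccc1OCC=C)c1cc(OC)c(OCOC)c(OC)c1)O
F3 | step 5 | 4-(allyloxy)-3-{[(1S,2R)-3-[(tert-butyldimethylsilyl)oxy]-1-[3,5-dimethoxy-4-(methoxymethoxy)phenyl]-2-hydroxypropyl]oxy}benzaldehyde | CC(C)(C)[Si](C)(C)OC[C@H]([C@@H](Oc1cc(C=O)ccc1OCC=C)c1cc(OC)c(OCOC)c(OC)c1)O
F4 | step 5 | 3-{[(1S,2R)-3-[(tert-butyldimethylsilyl)oxy]-1-[3,5-dimethoxy-4-(methoxymethoxy)phenyl]-2-hydroxypropyl]oxy}-4-hydroxybenzaldehyde | CC(C)(C)[Si](C)(C)OC[C@H]([C@@H](Oc1cc(C=O)ccc1O)c1cc(OC)c(OCOC)c(OC)c1)O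
F5 | step 5 | (2S,3S)-2-{[(tert-butyldimethylsilyl)oxy]methyl}-3-[3,5-dimethoxy-4-(methoxymethoxy)phenyl]-2,3-dihydro-1,4-benzodioxine-6-carbaldehyde | CC(C)(C)[Si](C)(C)OC[C@@H]1Oc2ccc(C=O)cc2O[C@H]1c1cc(OC)c(OCOC)c(OC)c1
F0 | step 3 | none | none
F6 | step 7 | ethyl (E)-3-[(2S,3S)-3-(4-hydroxy-3,5-dimethoxyphenyl)-2-(hydroxymethyl)-2,3-dihydro-1,4-benzodioxin-6-yl]prop-2-enoate | COc1cc([C@@H]2Oc3cc(/C=C/C(=O)OCC)ccc3O[C@H]2CO)cc(OC)c1O
F7 | step 7 | 4-[(2S,3S)-2-(hydroxymethyl)-6-[(E)-3-hydroxyprop-1-en-1-yl]-2,3-dihydro-1,4-benzodioxin-3-yl]-2,6-dimethoxyphenol | COc1cc([C@@H]2Oc3cc(/C=C/CO)ccc3O[C@H]2CO)cc(OC)c1O
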